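Of the free monomer charged, 3.1 mol% stands as pre-initiator in ochre, in grey and in both runs, so each pre-initiator has 32.3 monomer units to its share. I call this N, the charge per centre (the usual target degree of polymerisation). If each pre-initiator begins one chain, the length is N times the fraction of the charge in chains.

in all of them: pre-initiator 3.1 mol%

| run | free monomer | protic impurity | remark | time |
|---|---|---|---|---|
| beta | 0.55 M | 0.48 M | run made earlier |  |
| delta | 2.2 M | 0.48 M | run made earlier |  |
| ochre | 1.6 M | 0.480 M |  | 5.0 h |
| grey | 0.40 M | 0.480 M |  | 5.0 h |

- beta (time / h: monomer in chains / %, free monomer / %): 0.667: 1.1, 92.3; 1.33: 5.4, 81.0; 2.00: 8.9, 72.3; 2.50: 15.3, 64.6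
- delta (time / h: monomer in chains / %, free monomer / %): 0.200: 2.0, 95.4; 0.500: 7.9, 85.9; 1.00: 27.1, 66.4; 2.50: 63.4, 26.7

(each reading ± 1 percentage point)

1. which of the two ends with the longer chains by the average number of monomer units in a chain (chains begun, living or dead) ("neither" if they lie within 10%) (ochre / grey / neither)
2. average number of monomer units in a chain (chains begun, living or dead) at the end, ochre
3. average number of monomer units in a chain (chains begun, living or dead) at the end, grey

- the average divides the monomer in chains by the number of chains begun, living and dead together
- the earlier runs do not show the number of chains; that part of a forecast is a guess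

After a start-up I treat free monomer as a pseudo-first-order loss, dm/dt = −g·m, where m is the fraction left. The late readings give g = 0.607 h⁻¹ in delta and 0.193 h⁻¹ in beta. That is a power 0.826 of the charge, which I carry to ochre, 0.467 h⁻¹, and grey, 0.149 h⁻¹.

The ladder runs from the lag up through the monomer lifetimes, which are my estimates. The lag, read from delta, is 0.326 h. Ochre's monomer lifetime, 2.14 h, is longer than that but shorter than the 5.0 h asked. Grey's lifetime, 6.73 h, is longer than the time asked.

Let φ be monomer in chains over monomer consumed. At the last readings it is 0.865 in delta and 0.432 in beta, twice for 4.00 times the charge. So I scale φ by the square root of the charge, to 0.738 in ochre and 0.369 in grey.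

m = exp(−g·(t − lag)): ochre 11.3%, grey 49.9%

length = N·φ·(share consumed): ochre 21.1, grey 5.96

The forecast says ochre, with 23 against 8, both above mine, and adds: “chain count is a guess”.

The flask gives ochre, 23.7 against 8.50, so the forecast stands.

    free monomer + initiator → living end + monomer in chains (k = 0.0190 L mol⁻¹ min⁻¹)
    free monomer + living end → monomer in chains + living end, rate k2*[living end]*[free monomer] (k = 0.150 L mol⁻¹ min⁻¹)
    protic impurity + free monomer → quenched substrate (k = 0.00410 L mol⁻¹ min⁻¹)
    pre-initiator → initiator (k = 0.110 min⁻¹)

In ochre, N times the 71.6% in chains gives 23.1. In grey, N times 20.6% gives 6.65, under its 8.50, and there 0.00271 M of initiator still stands beside 0.00969 M of living end. The forecast's 23 belongs to a loading of 3.1 mol%. Ochre with 0.78 mol% has N = 128, and 31.8% stands in chains, so N gives 40.8, and that flask gives 40.9.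

The data are calculated from invented constants; scatter was added.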